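The route rests on cutting the bond between the acetoxy-bearing carbon (C2 of the tridecyl side chain) and the adjacent chain methylene (C3). That carbon is an esterified dialkyl carbinol and the chain beyond it is unbranched. The bond is therefore made by a nickel-catalysed enantioconvergent reductive coupling. Arylacetaldehyde 6 and acetyl bromide give a racemic 1-bromoalkyl acetate, which couples with 1-undecene and a hydrosilane. One operation forms the C–C bond, sets the (R) centre and installs the acetate. No free hydroxyl ever faces the ortho carboxyl of the benzene ring, so lactonisation to the dihydroisocoumarin is excluded. The precursor is a benzyl-protected 2-(2-oxoethyl)benzoate made by carboxylate-directed C–H allylation and ozonolysis.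

Key step: step 4

The enantiomer of the bis(oxazoline) ligand is chosen to deliver the (R)-acetate. A pilot run shows the sense of induction, and both enantiomers are equally available.

Step 1
Reactants: 1 4-hydroxy-2-methoxybenzoic acid
Product: 2 4-(benzyloxy)-2-methoxybenzoic acid
Conditions: BnBr, NaOH, EtOH/H2O, reflux; then aq. HCl
Reagents that add atoms: benzyl bromide, BrCc1ccccc1
Why: Williamson ether synthesis on the dianion, in which the phenoxide is far more nucleophilic than the carboxylate and the hot aqueous hydroxide keeps the carboxyl group free.

Step 2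
Reactants: 2 4-(benzyloxy)-2-methoxybenzoic acid
Product: 4 benzyl 2-allyl-4-(benzyloxy)-6-methoxybenzoate, via allyl acid 3 (not isolated)
Conditions: allyl acetate, [Ru(p-cymene)Cl2]2 (cat.), K3PO4, Cl3CCH2OH, 50 °C; solvent exchanged for DMF; BnBr, K2CO3, rt
Reagents that add atoms: allyl acetate, C=CCOC(C)=O; benzyl bromide, BrCc1ccccc1
Why: Carboxylate-directed ruthenium-catalysed ortho C–H allylation (cyclometalation, olefin insertion, β-acetoxy elimination) can only strike the single free ortho position, and the hindered acid 3 is then esterified by SN2 alkylation of its carboxylate, which is insensitive to the two ortho substituents.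

Step 3
Reactants: 4 benzyl 2-allyl-4-(benzyloxy)-6-methoxybenzoate
Product: 6 benzyl 4-(benzyloxy)-2-methoxy-6-(2-oxoethyl)benzoate, via ozonide 5 (not isolated)
Conditions: O3, CH2Cl2, −78 °C (stopped at consumption of 4); Me2S, −78 °C to rt
Reagents that add atoms: ozone, [O-][O+]=O
Why: Ozonolysis with reductive work-up, in which the isolated terminal alkene undergoes 1,3-dipolar cycloaddition with ozone much faster than the ester-deactivated arene or the benzyl groups react, and the neutral reduction of ozonide 5 spares the enolisable aldehyde.

Step 4
Reactants: 6 benzyl 4-(benzyloxy)-2-methoxy-6-(2-oxoethyl)benzoate; 7 1-undecene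
Product: 9 benzyl 2-[(2R)-2-acetoxytridecyl]-4-(benzyloxy)-6-methoxybenzoate, via bromoacetate 8 (not isolated)
Conditions: AcBr (1.0 equiv), CH2Cl2, 0 °C to rt, evaporate; then 7, NiBr2·diglyme (10 mol %), Ph-BOX [2,2'-(propane-2,2-diyl)bis(4-phenyl-4,5-dihydrooxazole)] (12 mol %, enantiomer chosen for the configuration of 9), (EtO)3SiH, K3PO4·H2O, Et2O, rt
Reagents that add atoms: acetyl bromide, CC(=O)Br
Why: Acetyl bromide adds across the aldehyde C=O of 6 to give the racemic 1-bromoalkyl acetate 8; a nickel hydride formed from the bis(oxazoline)–NiBr2 complex, (EtO)3SiH and K3PO4·H2O inserts 1-undecene in the anti-Markovnikov sense to give an n-undecylnickel species, low-valent nickel abstracts bromine from 8 to give a planar α-acetoxy radical, and radical capture followed by reductive elimination from trivalent nickel forms the CH2–CH(OAc) bond. The reaction type is the known nickel-catalysed enantioconvergent reductive coupling of racemic 1-bromoalkyl esters with olefins and a hydrosilane, including its four-component form that starts from aldehyde and acyl bromide. No ring is closed. The new stereocentre at the acetoxy carbon is controlled by the chiral ligand alone: both enantiomers of 8 converge on the same radical, whose faces are told apart through three very different substituents (coordinating acetoxy group, arylmethyl group, hydrogen), so the two flanking methylene groups need not be distinguished as they would in a ketone reduction. The step needs linear regioselectivity in the hydrometalation, secured by the terminal unbranched olefin, and chemoselectivity for the C–Br bond over benzyl ester, benzyl ether and acetate, secured by mild halogen abstraction at room temperature. Because the oxygen at this carbon is acetylated throughout, six-membered lactonisation onto the ortho ester cannot take place.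

Step 5
Reactants: 9 benzyl 2-[(2R)-2-acetoxytridecyl]-4-(benzyloxy)-6-methoxybenzoate
Product: 10 2-[(2R)-2-acetoxytridecyl]-4-hydroxy-6-methoxybenzoic acid
Conditions: H2 (1 atm), Pd/C, EtOAc, rt
Reagents that add atoms: none
Why: Catalytic hydrogenolysis cleaves both benzylic C–O bonds under neutral conditions, whereas the acetate sits on a non-benzylic secondary carbon and the stereocentre is not touched, so neither acyl loss nor lactonisation is expected.

Compound list
1 | 4-hydroxy-2-methoxybenzoic acid | COc1cc(O)ccc1C(=O)O | starting material
2 | 4-(benzyloxy)-2-methoxybenzoic acid | COc1cc(OCc2ccccc2)ccc1C(=O)O | intermediate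
3 | 2-allyl-4-(benzyloxy)-6-methoxybenzoic acid (not isolated) | C=CCc1cc(OCc2ccccc2)cc(OC)c1C(=O)O | intermediate
4 | benzyl 2-allyl-4-(benzyloxy)-6-methoxybenzoate | C=CCc1cc(OCc2ccccc2)cc(OC)c1C(=O)OCc1ccccc1 | intermediate
5 | benzyl 4-(benzyloxy)-2-methoxy-6-[(1,2,4-trioxolan-3-yl)methyl]benzoate (secondary ozonide, racemic, not isolated) | C1OOC(Cc2cc(OCc3ccccc3)cc(OC)c2C(=O)OCc2ccccc2)O1 | intermediate
6 | benzyl 4-(benzyloxy)-2-methoxy-6-(2-oxoethyl)benzoate | O=CCc1cc(OCc2ccccc2)cc(OC)c1C(=O)OCc1ccccc1 | intermediate
7 | 1-undecene | C=CCCCCCCCCC | starting material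
8 | benzyl 2-(2-acetoxy-2-bromoethyl)-4-(benzyloxy)-6-methoxybenzoate (racemic, not isolated) | CC(=O)OC(Br)Cc1cc(OCc2ccccc2)cc(OC)c1C(=O)OCc1ccccc1 | intermediate
9 | benzyl 2-[(2R)-2-acetoxytridecyl]-4-(benzyloxy)-6-methoxybenzoate | CCCCCCCCCCC[C@H](Cc1cc(OCc2ccccc2)cc(OC)c1C(=O)OCc1ccccc1)OC(C)=O | intermediate
10 | 2-[(2R)-2-acetoxytridecyl]-4-hydroxy-6-methoxybenzoic acid | CCCCCCCCCCC[C@H](Cc1cc(O)cc(OC)c1C(=O)O)OC(C)=O | target

Total step count: 5. Longest linear sequence: 5 steps (1 to 10).

Steps most likely to fail

1. Step 4.
- What may go wrong:
  - ionisation of the bromoacetate with participation of the neighbouring ester carbonyl and loss of the benzyl group before coupling;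
  - premature reduction of the C–Br bond by the nickel hydride;
  - insufficient facial selectivity at radical capture.
- Fallback, setting out from 6 and 7 and returning at 9. 1-Undecene is hydroborated with Et2BH to diethyl(undecyl)borane F1. Boron–zinc exchange with Et2Zn, with the volatiles removed in vacuo, gives diundecylzinc F2. F2 is added to 6 in toluene at −20 °C with Ti(OiPr)4 and catalytic (1S,2S)-1,2-bis(trifluoromethanesulfonamido)cyclohexane. By analogy with simple aldehydes, this ligand should direct attack to the face that leads to the (R)-carbinol. The metal alkoxide of benzyl 4-(benzyloxy)-2-[(2R)-2-hydroxytridecyl]-6-methoxybenzoate F3 is acetylated in the same flask with Ac2O/DMAP before it can lactonise, which gives 9.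

2. Step 2.
- What may go wrong:
  - sluggish cyclometalation of the electron-rich acid;
  - migration of the allyl double bond into conjugation;
  - cyclisation of the acid onto the alkene.
- Fallback, setting out from 2 and returning at 6, so that steps 2 and 3 are both bypassed. Redox-neutral C–H annulation of 2 with vinylene carbonate under [Cp*Rh(MeCN)3](SbF6)2 catalysis gives 6-(benzyloxy)-8-methoxy-1H-isochromen-1-one F4. Aqueous KOH, followed by careful acidification, opens the enol lactone to 4-(benzyloxy)-2-methoxy-6-(2-oxoethyl)benzoic acid F5, which is in equilibrium with its cyclic lactol. Alkylation of the carboxylate with BnBr/KHCO3 in DMF gives 6.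

3. Step 3.
- What may go wrong:
  - over-oxidation of the dialkoxyarene or of the benzylic C–H bonds of the benzyl groups by ozone;
  - cyclodehydration of the aldehyde onto the ester during purification.
- Fallback, setting out from 4 and returning at 6. A Lemieux–Johnson oxidation is used (K2OsO4·2H2O cat., NaIO4, 2,6-lutidine, dioxane/H2O, rt). Osmylation touches only the alkene. Benzyl 4-(benzyloxy)-2-(2,3-dihydroxypropyl)-6-methoxybenzoate F6 is cleaved by periodate as it forms, and crude 6 is taken into step 4 without chromatography.

Further compounds
F1 | step 4 | diethyl(undecyl)borane | CCCCCCCCCCCB(CC)CC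
F2 | step 4 | diundecylzinc | CCCCCCCCCCC[Zn]CCCCCCCCCCC
F3 | step 4 | benzyl 4-(benzyloxy)-2-[(2R)-2-hydroxytridecyl]-6-methoxybenzoate (formed as its metal alkoxide) | CCCCCCCCCCC[C@H](Cc1cc(OCc2ccccc2)cc(OC)c1C(=O)OCc1ccccc1)O
F4 | step 2 | 6-(benzyloxy)-8-methoxy-1H-isochromen-1-one | O=C1OC=Cc2cc(OCc3ccccc3)cc(OC)c12
F5 | step 2 | 4-(benzyloxy)-2-methoxy-6-(2-oxoethyl)benzoic acid | O=CCc1cc(OCc2ccccc2)cc(OC)c1C(=O)O
F6 | step 3 | benzyl 4-(benzyloxy)-2-(2,3-dihydroxypropyl)-6-methoxybenzoate (racemic) | OCC(O)Cc1cc(OCc2ccccc2)cc(OC)c1C(=O)OCc1ccccc1
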